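## Retrosynthetic overview

1. Key disconnection: O1–C2 (ring C) and C4a–C5 (ring A) are cut in the same operation, so the hexasubstituted benzene ring is grown from an open chain and never bought (chromanone numbering throughout).
2. C5–C8 with prenyl and methoxy already in place: methyl 4-methoxyacetoacetate 1 + prenyl bromide 2 → keto ester 3.
3. C8–C8a disconnection: acetyl donor 4 extends 3 to diketo ester 5.
4. C4a–C4 disconnection: enantiopure trans-glycidate 6 (source of C2, C3, C4 and of both stereocentres) acylates the terminal methyl of 5 → open-chain epoxy triketo ester 7.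
5. Ring order, one flask from 7: ring C first (pyranone 8, acid, fixes O1 next to the methoxy carbon), ring A second (Claisen aromatisation to target 9).

Assumption: methyl (2R,3S)-3-phenyloxirane-2-carboxylate (6), the enantiopure trans-glycidate made on scale as a paclitaxel side-chain intermediate, is bought.

## Route

Step 1
Reactants: 1 methyl 4-methoxy-3-oxobutanoate; 2 1-bromo-3-methylbut-2-ene
Product: 3 methyl 2-(2-methoxyacetyl)-5-methylhex-4-enoate
Conditions: K2CO3 (1.5 equiv), acetone, 0 °C → rt (1 in 1.2-fold excess)
Reagents that add atoms: none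
Why: K2CO3 removes the doubly activated C2 proton and the soft enolate is C-alkylated by the allylic bromide (acetoacetic ester alkylation, SN2), which places the prenyl group on the future C6; the new stereocentre is irrelevant because this carbon becomes aromatic.

Step 2
Reactants: 3 methyl 2-(2-methoxyacetyl)-5-methylhex-4-enoate; 4 N-methoxy-N-methylacetamide
Product: 5 methyl 4-methoxy-2-(3-methylbut-2-en-1-yl)-3,5-dioxohexanoate
Conditions: LiN(iPr)2 (2.2 equiv), THF, −78 → 0 °C; then 4 (1.1 equiv), −78 → −20 °C; AcOH
Reagents that add atoms: none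
Why: the second deprotonation takes place at the methoxymethyl carbon and this more reactive γ-site attacks the Weinreb amide, whose chelated tetrahedral adduct stops at the ketone (γ-acylation of a β-keto ester dianion, Huckin–Weiler type, combined with the Weinreb ketone synthesis); no controlled stereocentre is formed.

Step 3
Reactants: 5 methyl 4-methoxy-2-(3-methylbut-2-en-1-yl)-3,5-dioxohexanoate (2.1 equiv); 6 methyl (2R,3S)-3-phenyloxirane-2-carboxylate
Product: 7 methyl 4-methoxy-2-(3-methylbut-2-en-1-yl)-3,5,7-trioxo-7-[(2R,3S)-3-phenyloxiran-2-yl]heptanoate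
Conditions: LiN(iPr)2 (6.5 equiv), THF, −78 → 0 °C; then 6, −78 → −40 °C; AcOH, −78 °C; aq. NaH2PO4/Na2HPO4 (pH 7); crude 7 used at once (surplus 5 is inert in step 4)
Reagents that add atoms: none
Why: after triple deprotonation the terminal methyl carbanion is the only non-stabilised and most nucleophilic site and adds to the non-enolisable ester carbonyl of 6 faster than to the epoxide, while the polyanionic product cannot cyclise before the buffered quench (Claisen condensation of a β,δ-diketo ester trianion); both epoxide stereocentres are carried over unchanged from 6.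

Step 4
Reactants: 7 methyl 4-methoxy-2-(3-methylbut-2-en-1-yl)-3,5,7-trioxo-7-[(2R,3S)-3-phenyloxiran-2-yl]heptanoate
Product: 9 (2R,3R)-3,5,7-trihydroxy-8-methoxy-6-(3-methylbut-2-en-1-yl)-2-phenyl-2,3-dihydro-4H-chromen-4-one, via pyranone keto ester 8 (not isolated)
Conditions: CSA (10 mol%), CH2Cl2, 0 °C → rt, Ar; then DBU (3 equiv), rt; aq. NaH2PO4
Reagents that add atoms: none
Why: Proposed new method: under acid the only oxygen that can reach the benzylic epoxide carbon through a six-membered transition state is the enol oxygen of the carbonyl next to the methoxy-bearing carbon, so anti (6-endo) opening closes ring C, sets C2 by inversion while C3 keeps the epoxide configuration (trans, 2R,3R) and fixes O1 next to the methoxy carbon before ring A exists; DBU then forms the extended enolate of the resulting vinylogous ester, whose pyranone α-carbon (future C4a) attacks the methyl ester in a six-membered Claisen (Dieckmann-type) closure, and loss of methanol with tautomerisation gives aromatic ring A, the rival aldol mode being unable to aromatise because the ester α-carbon carries the prenyl group; the closest known reaction types are the acid-catalysed cyclisation of 2'-hydroxychalcone epoxides to trans-dihydroflavonols and the biomimetic Claisen cyclisation of 3,5,7-triketo esters to acylphloroglucinols.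

## Compound list

1 | methyl 4-methoxy-3-oxobutanoate | COCC(=O)CC(=O)OC | starting material
2 | 1-bromo-3-methylbut-2-ene (prenyl bromide) | CC(C)=CCBr | starting material
3 | methyl 2-(2-methoxyacetyl)-5-methylhex-4-enoate (racemic at C2) | COCC(=O)C(CC=C(C)C)C(=O)OC | intermediate
4 | N-methoxy-N-methylacetamide | CC(=O)N(C)OC | starting material
5 | methyl 4-methoxy-2-(3-methylbut-2-en-1-yl)-3,5-dioxohexanoate (epimer and enol mixture) | COC(=O)C(CC=C(C)C)C(=O)C(OC)C(C)=O | intermediate
6 | methyl (2R,3S)-3-phenyloxirane-2-carboxylate | COC(=O)[C@@H]1O[C@H]1c1ccccc1 | starting material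
7 | methyl 4-methoxy-2-(3-methylbut-2-en-1-yl)-3,5,7-trioxo-7-[(2R,3S)-3-phenyloxiran-2-yl]heptanoate (epimer and enol mixture at C2 and C4) | COC(=O)C(CC=C(C)C)C(=O)C(OC)C(=O)CC(=O)[C@@H]1O[C@H]1c1ccccc1 | intermediate
8 | methyl 2-{2-[(2R,3R)-3-hydroxy-4-oxo-2-phenyl-3,4-dihydro-2H-pyran-6-yl]-2-methoxyacetyl}-5-methylhex-4-enoate (formed in the flask in step 4) | COC(=O)C(CC=C(C)C)C(=O)C(OC)C1=CC(=O)[C@H](O)[C@@H](c2ccccc2)O1 | intermediate
9 | (2R,3R)-3,5,7-trihydroxy-8-methoxy-6-(3-methylbut-2-en-1-yl)-2-phenyl-2,3-dihydro-4H-chromen-4-one | COc1c(O)c(CC=C(C)C)c(O)c2c1O[C@H](c1ccccc1)[C@@H](O)C2=O | target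

## Step count and fallbacks

Total steps: 4. Longest linear sequence: 4 (1 → 3 → 5 → 7 → 9).

Steps most likely to fail:

Step 4 (double cyclisation). The risk is that the Claisen closure of ring A stalls at the unreactive β-keto ester enolate, or that base erodes the C2/C3 centres. In the fallback, ring A is closed thermally through an acylketene instead of by base. It sets out from 8, obtained by stopping step 4 after the acid stage. The 3-hydroxyl is capped (TESCl, imidazole, CH2Cl2) to give methyl 2-{2-methoxy-2-[(2R,3R)-4-oxo-2-phenyl-3-(triethylsilyloxy)-3,4-dihydro-2H-pyran-6-yl]acetyl}-5-methylhex-4-enoate F1. Heating (xylene, 140 °C) expels methanol from the β-keto ester; the acylketene is captured by the pyranone α-carbon and tautomerisation gives (2R,3R)-5,7-dihydroxy-8-methoxy-6-(3-methylbut-2-en-1-yl)-2-phenyl-3-(triethylsilyloxy)-2,3-dihydro-4H-chromen-4-one F2. AcOH/THF/H2O removes the silyl group and the route is rejoined at 9.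

Step 3 (trianion acylation). The risk is proton transfer or attack on the epoxide, giving low conversion of 6. In the fallback, the C4a–C4 bond is made by aldol addition and the ketone by oxidation. It sets out from 6, which is reduced (iBu2AlH, CH2Cl2, −78 °C) to (2R,3S)-3-phenyloxirane-2-carbaldehyde F3. The trianion of 5 adds to the aldehyde at −78 °C (1:1, no surplus of 5 because the aldolate is not acidic) to give methyl 7-hydroxy-4-methoxy-2-(3-methylbut-2-en-1-yl)-3,5-dioxo-7-[(2S,3S)-3-phenyloxiran-2-yl]heptanoate F4. The epoxide has the same spatial arrangement as in 6; the descriptor changes by priority only. Dess–Martin periodinane (CH2Cl2, NaHCO3, 0 °C) oxidises the carbinol and the route is rejoined at 7.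

Step 2 (dianion acetylation). The risk is enolisation of the amide by the dianion or incomplete γ-deprotonation. In the fallback, a neutral Mukaiyama-type acylation replaces the dianion. It sets out from 3: Et3N/TMSCl gives the silyl enol ether methyl 2-[2-methoxy-1-(trimethylsilyloxy)ethylidene]-5-methylhex-4-enoate F5. LiN(iPr)2 then TMSCl gives 1,4-dimethoxy-2-(3-methylbut-2-en-1-yl)-1,3-bis(trimethylsilyloxy)buta-1,3-diene F6, whose terminal methoxy-bearing carbon is acylated by acetyl chloride (CH2Cl2, −78 → 20 °C). Aqueous work-up hydrolyses the remaining silyl enol ether and the route is rejoined at 5.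

## Further compounds

F1 | step 4 | methyl 2-{2-methoxy-2-[(2R,3R)-4-oxo-2-phenyl-3-(triethylsilyloxy)-3,4-dihydro-2H-pyran-6-yl]acetyl}-5-methylhex-4-enoate | COC(=O)C(CC=C(C)C)C(=O)C(OC)C1=CC(=O)[C@H](O[Si](CC)(CC)CC)[C@@H](c2ccccc2)O1
F2 | step 4 | (2R,3R)-5,7-dihydroxy-8-methoxy-6-(3-methylbut-2-en-1-yl)-2-phenyl-3-(triethylsilyloxy)-2,3-dihydro-4H-chromen-4-one | COc1c(O)c(CC=C(C)C)c(O)c2c1O[C@H](c1ccccc1)[C@@H](O[Si](CC)(CC)CC)C2=O
F3 | step 3 | (2R,3S)-3-phenyloxirane-2-carbaldehyde | O=C[C@@H]1O[C@H]1c1ccccc1
F4 | step 3 | methyl 7-hydroxy-4-methoxy-2-(3-methylbut-2-en-1-yl)-3,5-dioxo-7-[(2S,3S)-3-phenyloxiran-2-yl]heptanoate | COC(=O)C(CC=C(C)C)C(=O)C(OC)C(=O)CC(O)[C@@H]1O[C@H]1c1ccccc1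
F5 | step 2 | methyl 2-[2-methoxy-1-(trimethylsilyloxy)ethylidene]-5-methylhex-4-enoate | COCC(O[Si](C)(C)C)=C(CC=C(C)C)C(=O)OC
F6 | step 2 | 1,4-dimethoxy-2-(3-methylbut-2-en-1-yl)-1,3-bis(trimethylsilyloxy)buta-1,3-diene | COC=C(O[Si](C)(C)C)C(CC=C(C)C)=C(OC)O[Si](C)(C)C
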